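The earlier runs and the new flask are simulated from invented constants.

Which of the flasks birch, elm, alder and cedar ends with the most target after 30 min, and how much does each hold? The meeting had these before it:

| flask | substrate | first nucleophile | solid second nucleophile | remark | time |
|---|---|---|---|---|---|
| blue | 20 mM | 22 mM | 80 mM | run made earlier |  |
| green | 30 mM | 22 mM | 80 mM | run made earlier |  |
| birch | 20 mM | 22.0 mM (fed, over 20 min) | 80.0 mM | all else is in the flask from the start; the feed brings no volume worth counting | 30 min |
| elm | 20 mM | 22.0 mM | 80.0 mM | everything together at the start | 30 min |
| alder | 20 mM | 22.0 mM (fed, over 5.0 min) | 80.0 mM | all else is in the flask from the start; the feed brings no volume worth counting | 30 min |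
| cedar | 20 mM (fed, over 20 min) | 22.0 mM | 80.0 mM | all else is in the flask from the start; the feed brings no volume worth counting | 30 min |

| run | time / min | target / % |
|---|---|---|
| blue | 1.50 | 1.6 |
| blue | 5.00 | 5.8 |
| blue | 8.00 | 5.4 |
| blue | 12.0 | 9.6 |
| blue | 20.0 | 14.9 |
| green | 0.250 | 0.2 |
| green | 0.417 | 1.0 |
| green | 0.833 | 2.3 |
| green | 1.50 | 0.8 |
| green | 3.00 | 4.8 |

(scatter of a reading: 1 percentage point)

- amounts and yields of target count idle adduct too
- given per volume of solution although it is solid: solid second nucleophile
- reactions considered so far: substrate -> intermediate; first nucleophile + intermediate -> target; second nucleophile + intermediate -> other capture product; intermediate -> solvolysis product; first nucleophile + target <-> idle adduct; solid second nucleophile <-> second nucleophile; intermediate -> decomposed reagent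
- at the start none of the solid second nucleophile is in solution

* the flask with the highest amount of target, in percent of the substrate charged ("all alike" if they lie within 1.5 percentage points) (birch / elm / alder / cedar / all alike)
* final target, as a percentage of the substrate charged, in birch
* final target, as a percentage of the substrate charged, in elm
* final target, as a percentage of the substrate charged, in alder
* final target, as a percentage of the substrate charged, in cedar

The chair opened with the blue run, which has elm's charges and read 14.9 % of target at 20.0 min, a reading with a scatter of 1 percentage point.

The kineticist proposed dividing the rate of target formation by the rate of substrate loss, so that the clock drops out and the share of the intermediate captured as target remains, a selectivity factor. As her own working assumption, she took this share to move in step with the fraction of the first nucleophile's charge on hand. For birch, she reckoned one minus the feed time over twice the run time, 0.667, ignoring consumption, and called this time-averaged fraction of the charge on hand the dose fraction. For alder the same sum gives 0.917, and for elm it is one. She therefore expected birch and alder to hold those fractions of elm's target.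

The chair objected that cedar receives its substrate by feed, so the dose fraction does not speak to it, and she agreed.

The forecast then gave 20.5 % for elm (17.5 % to 24 %), 14.5 % for birch (10 % to 19 %), 19 % for alder (15.5 % to 23 %) and 13.5 % for cedar (10 % to 17 %), and it named elm as highest. Its ground was: “Feeding the first nucleophile starves capture early, while the intermediate is lost to other routes.” The kineticist noted that its birch-to-elm ratio, 0.707, stands a little higher than her 0.667.

The flasks give 18.0 % in elm, 11.0 % in birch, 15.8 % in alder and 13.6 % in cedar, so elm is highest, as forecast, and each value lies inside its forecast range.

    substrate → intermediate (k = 0.0360 min⁻¹)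
    first nucleophile + intermediate → target (k = 1300 M⁻¹ min⁻¹)
    second nucleophile + intermediate → other capture product (k = 1900 M⁻¹ min⁻¹)
    intermediate → solvolysis product (k = 38.0 min⁻¹)
    first nucleophile + target ⇌ idle adduct, settled at all times (K = 76.0 M⁻¹)
    solid second nucleophile ⇌ second nucleophile, rate k6*(cs6 - [second nucleophile]) while solid is left; crystals form when [second nucleophile] > cs6 (solubility = 17.0 mM, k = 0.440 min⁻¹)
    intermediate → decomposed reagent (k = 0.390 min⁻¹)

Birch held 0.611 of elm's target against a dose fraction of 0.667, and alder held 0.878 against 0.917. The neighbouring flask is birch with a quarter of its first nucleophile, 5.5 mM, fed over the same time. Its dose fraction, measured against elm's charge, is therefore 0.167, and multiplying this by elm's 18.0 % gives 3.01 %. That neighbouring flask ended with 3.29 % of target.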